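**Slow step.** I began from how slowly the starting material goes, a slowness to be held against the time a vessel gives it: 50 min in west, 50 min on average in north-east, and in north-west from 50 min for the first of the dose down to 10.0 min for the last of it.

| flask | starting material | free catalyst | remark | time |
|---|---|---|---|---|
| eta | 18 mM | 18 µM | run made earlier |  |
| gamma | 18 mM | 36 µM | run made earlier |  |
| north-east | 18 mM | 18 µM | a single well-mixed tank run continuously and read at steady state, 50 min in it on average |  |
| north-west | 18 mM (fed, over 40.0 min) | 18 µM | a stirred flask in which starting material is dosed at a steady rate over 40.0 min without added volume, worked up at 50 min | 50 min |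
| west | 18 mM | 18 µM | everything together in a closed stirred flask, run for 50 min | 50 min |

| run | time / min | target / % | starting material / % |
|---|---|---|---|
| eta | 2.50 | 24 | 77 |
| eta | 5.00 | 44 | 53 |
| eta | 8.00 | 65 | 38 |
| eta | 15.0 | 90 | 14 |
| eta | 30.0 | 99 | 1 |
| gamma | 0.417 | 6 | 92 |
| gamma | 1.33 | 24 | 77 |
| gamma | 2.50 | 38 | 64 |
| gamma | 4.00 | 59 | 43 |
| gamma | 5.00 | 65 | 32 |

(readings scatter by 2 percentage points)

- the stated concentrations are those of everything mixed, before any reaction; amounts are the same in each set-up
- the numbers in the tables scatter with a standard deviation of 2 percentage points
- the feed brings no volume worth counting
- the earlier runs were made in a closed, stirred flask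

- the set-up with the highest amount of target at the outlet or at the end, in percent of the starting material put in ("none" if the first two lie within 2 percentage points) (north-east / north-west / west / none)
- amount of target at the outlet or at the end, in percent of the starting material put in, north-east
- amount of target at the outlet or at the end, in percent of the starting material put in, north-west
- amount of target at the outlet or at the end, in percent of the starting material put in, west

**Two times.** The eta run has the charge of the flasks asked about, and at 30.0 min its target and starting material summed to 100%, so I reckoned with no side route. Read as pseudo-first-order up to 15.0 min, it gave a lifetime of 7.63 min, which left 13.2% starting material in north-east.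

**Second round.** I went round again, using the stretch of the eta run that ends nearest that level, 8.00 min to 15.0 min. There the lifetime of starting material, the time in which it falls by a factor e, was 7.01 min, shorter than before. The 50 min of west and north-east over this lifetime is 7.13. My reckoning gave north-east 87.7%, north-west 95.8% and west 99.9%.

**The forecast.** It named west, with 99.5% there, 95.5% in north-west and 87.5% in north-east, noting a rate “drifting up slightly as starting material falls”.

**The flasks.** The highest was west at >99.9%, more than north-west at 96.9% and north-east at 88.9%, whose outlet held 11.0% starting material.

    starting material + free catalyst ⇌ catalyst intermediate A (K = 1200 /M, k = 520 /M/s)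
    catalyst intermediate A → catalyst intermediate B (k = 2.30 /s)
    catalyst intermediate B → free catalyst + target (k = 130 /s)
    2 free catalyst ⇌ resting dimer, settled at all times (K = 60000 /M)
    2 free catalyst → spent catalyst (k = 22.0 /M/s)

**Longer tank.** To pass north-west, north-east needed more than 96.9%. With my lifetime of 7.01 min, ten times the residence time reckons to 98.6%. That tank gave 97.7%, while west at ten times the time stood at 100%.

The earlier runs and the new flask stem from a simulated flask with made-up constants, and the scatter is random.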